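Readings and results were computed on assumed constants.

A small charge is worth planning on paper, so before spending any Z on Friday's flask I want to know how much of it reaches E.

| flask | Z | X | E | time |
|---|---|---|---|---|
| Monday's | 0.400 M | 0.800 M |  |  |
| Wednesday's | 0.400 M | 0.800 M | 0.120 M |  |
| Friday's | 1.00 M | 2.00 M |  | 24 min |

| run | time / min | [E] / M |
|---|---|---|
| Monday's run | 0.86 | 0.010 |
| Monday's run | 2.6 | 0.032 |
| Monday's run | 5.0 | 0.092 |
| Monday's run | 7.9 | 0.159 |
| Monday's run | 11 | 0.219 |
| Monday's run | 15 | 0.271 |
| Monday's run | 19 | 0.297 |
| Monday's run | 24 | 0.313 |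
| Wednesday's run | 0.86 | 0.142 |
| Wednesday's run | 2.6 | 0.209 |
| Wednesday's run | 5.0 | 0.288 |
| Wednesday's run | 7.9 | 0.381 |
| Wednesday's run | 11 | 0.417 |
| Wednesday's run | 15 | 0.444 |
| Wednesday's run | 19 | 0.457 |
| Wednesday's run | 24 | 0.458 |

(standard deviation of a reading: 0.004 M)

* E in the Friday's run at 24 min, as a share of the Z charged

- Overall: Z + X -> E.
- Constant volume, constant temperature.
- A reading of a species includes what of it is bound.

E speeds its own formation. By 2.6 min, Monday's flask has made 0.0320 M, while Wednesday's, from the same Z and X with E added, has made 0.0890 M, more. Yet by 24 min neither flask has made as much E as the Z charged, and Z is the limiting reagent. Wednesday's E rises by 0.00100 M over its last interval, less than the scatter, though E stands at its highest there.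

I read the shortfall as Z lost to a leak, first order in Z, racing a path that runs on Z, X and E together. The shortfall share should then follow the ratio of the leak to that path. So I take the share of the Z charged that is not E at 24 min and multiply it by E and X at the point where the E made is half of the Z charged. I call this product the leak constant, and each run gives it separately:

Monday: 21.8% × 0.200 M × 0.600 M = 0.0261 M^2

Wednesday: 15.5% × 0.320 M × 0.600 M = 0.0298 M^2

The two part a little. Monday's E is still rising, by 0.0160 M over its last interval, more than Wednesday's, so Monday's shortfall is not final. Further E would lower Monday's figure, which widens the gap instead of closing it, so waiting does not reconcile the two. I keep Wednesday's figure, from the flask whose readings have flattened, and hold Monday's beside it as the other value.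

Friday's halfway product is 0.750 M^2, larger than Wednesday's 0.192 M^2, so I expect Friday's E to have flattened by 24 min as well. Wednesday's constant then gives a yield of 96.0%, and Monday's gives 96.5%.

The forecast says 90%, below my figure: “If the death tracks turnover or E, Friday falls short”.

Friday's flask gives 96.0%.

    Z → Q (0.1080 min⁻¹)
    Q + X → E (0.7620 M⁻¹ min⁻¹)
    Q → L (0.1992 min⁻¹)
    Z + X + E → 2 E (0.9660 M⁻² min⁻¹)
    Z + X ⇌ ZX, settled at all times (0.6200 M⁻¹)

The E made comes to half of the Z charged at 5.76 min in Wednesday's run, against 9.73 min in Monday's. Friday's shortfall of 4.05%, multiplied by its halfway product, gives a leak constant of 0.0304 M^2.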